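**Plan**

1. Retrosynthesis first removes the five benzyl ethers and the ring A O‑methyl group, then cuts ring A at two C–C bonds: C(aroyl)–C(OH) and C(CH2Ar)–C(OMe).
2. This cut is open because ring A is a phloroglucinol. Its carbon bearing the ring B ketone, the C–OH carbon next to it and the carbon bearing the bridging CH2 are C2, C3 and C4 of a 1,5‑diarylpentane‑1,3‑dione. The remaining C(O)–CH–C(O) triad is a malonyl unit.
3. The diketone is cut at C4–C5 into the dianion of the ring B aroylacetone and a ring C benzylic bromide. The bromide's CH2 comes from formylation of ring C, and the ring C/ring D benzophenone is cut at the ring C aryl–carbonyl bond (aryllithium plus ring D aldehyde, then oxidation).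
4. Forward: rings B, C and D are bought as benzenoid building blocks. The C/D ketone is made first, ring C is homologated by one carbon, and the chain is joined to the ring B diketone. Ring A is the only ring built, by [3+3] annulation with malonyl dichloride, followed by para‑O‑methylation and hydrogenolysis.
5. The target has no stereocentre. The single carbinol centre formed on the way (step 5) is racemic and is removed by oxidation in step 6.

Key step: step 15

Assumption: 5‑methoxybenzene‑1,3‑diol and 2,4‑dihydroxy‑6‑methylbenzaldehyde are taken as purchasable, and enol and enol ether geometries are left uncontrolled because every isomer converges on aromatic ring A.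

**Step 1**
Reactants: 1 5‑methoxybenzene‑1,3‑diol
Product: 2 2‑iodo‑5‑methoxybenzene‑1,3‑diol
Conditions: I2 (1.05 equiv), NaHCO3, THF/H2O, 0 °C
Reagents that add atoms: iodine, II
Why: Electrophilic aromatic iodination under bicarbonate buffering should go to the carbon flanked by both hydroxyls (also para to the methoxyl), as it does with resorcinol and its 5‑alkyl homologues.

**Step 2**
Reactants: 2 2‑iodo‑5‑methoxybenzene‑1,3‑diol
Product: 3 1,3‑bis(benzyloxy)‑2‑iodo‑5‑methoxybenzene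
Conditions: BnBr (2.3 equiv), K2CO3, DMF, 20 °C
Reagents that add atoms: benzyl bromide, BrCc1ccccc1
Why: Williamson ether synthesis on two free phenols that have no competing nucleophilic site.

**Step 3**
Reactants: 4 2,4‑dihydroxy‑6‑methylbenzaldehyde
Product: 5 4‑(benzyloxy)‑2‑hydroxy‑6‑methylbenzaldehyde
Conditions: BnBr (1.05 equiv), NaHCO3, KI (cat.), MeCN, 80 °C
Reagents that add atoms: benzyl bromide, BrCc1ccccc1
Why: Williamson mono‑etherification, selective because the weak base ionises only the more acidic 4‑hydroxyl while the 2‑hydroxyl stays hydrogen‑bonded to the aldehyde.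

**Step 4**
Reactants: 5 4‑(benzyloxy)‑2‑hydroxy‑6‑methylbenzaldehyde
Product: 6 4‑(benzyloxy)‑2‑methoxy‑6‑methylbenzaldehyde
Conditions: MeI, K2CO3, DMF, 40 °C
Reagents that add atoms: iodomethane, CI
Why: Williamson methylation of the remaining chelated phenol, which needs the stronger base and a polar aprotic solvent but has no competing site.

**Step 5**
Reactants: 3 1,3‑bis(benzyloxy)‑2‑iodo‑5‑methoxybenzene; 6 4‑(benzyloxy)‑2‑methoxy‑6‑methylbenzaldehyde
Product: 8 (±)‑[2,6‑bis(benzyloxy)‑4‑methoxyphenyl][4‑(benzyloxy)‑2‑methoxy‑6‑methylphenyl]methanol, via aryllithium 7 (not isolated)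
Conditions: n‑BuLi (1.05 equiv), THF, −78 °C; then 6, −78 → 0 °C; aq. NH4Cl
Reagents that add atoms: none
Why: Iodine–lithium exchange at −78 °C is faster than any attack on the benzyl ethers, and the aryllithium adds 1,2 to the non‑enolisable aldehyde (aryllithium addition); the carbinol carbon forms racemic and becomes sp2 in step 6.

**Step 6**
Reactants: 8 (±)‑[2,6‑bis(benzyloxy)‑4‑methoxyphenyl][4‑(benzyloxy)‑2‑methoxy‑6‑methylphenyl]methanol
Product: 9 [2,6‑bis(benzyloxy)‑4‑methoxyphenyl][4‑(benzyloxy)‑2‑methoxy‑6‑methylphenyl]methanone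
Conditions: Dess–Martin periodinane, CH2Cl2, 20 °C
Reagents that add atoms: none
Why: Dess–Martin oxidation of a secondary diaryl carbinol to the ketone is mild and neutral and tolerates benzyl and methyl ethers.

**Step 7**
Reactants: 9 [2,6‑bis(benzyloxy)‑4‑methoxyphenyl][4‑(benzyloxy)‑2‑methoxy‑6‑methylphenyl]methanone
Product: 11 2,4‑bis(benzyloxy)‑3‑[4‑(benzyloxy)‑2‑methoxy‑6‑methylbenzoyl]‑6‑methoxybenzaldehyde, via iminium chloride 10 (not isolated)
Conditions: POCl3, DMF, 0 → 60 °C; then aq. NaOAc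
Reagents that add atoms: N,N‑dimethylformamide, CN(C)C=O; water, O
Why: Vilsmeier–Haack formylation should take one of the two symmetry‑equivalent free carbons of ring C, each ortho, ortho and para to three ether oxygens, ahead of ring D, whose free carbons have only two ether donors, and the first formyl group deactivates ring C against a second.

**Step 8**
Reactants: 11 2,4‑bis(benzyloxy)‑3‑[4‑(benzyloxy)‑2‑methoxy‑6‑methylbenzoyl]‑6‑methoxybenzaldehyde
Product: 12 [2,6‑bis(benzyloxy)‑3‑(hydroxymethyl)‑4‑methoxyphenyl][4‑(benzyloxy)‑2‑methoxy‑6‑methylphenyl]methanone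
Conditions: NaBH4, THF/MeOH, 0 °C
Reagents that add atoms: none
Why: Borohydride reduction is chemoselective for the aldehyde because the diaryl ketone is shielded by four ortho substituents and twisted out of conjugation.

**Step 9**
Reactants: 12 [2,6‑bis(benzyloxy)‑3‑(hydroxymethyl)‑4‑methoxyphenyl][4‑(benzyloxy)‑2‑methoxy‑6‑methylphenyl]methanone
Product: 13 [2,6‑bis(benzyloxy)‑3‑(bromomethyl)‑4‑methoxyphenyl][4‑(benzyloxy)‑2‑methoxy‑6‑methylphenyl]methanone
Conditions: PBr3 (0.4 equiv), Et2O/CH2Cl2, 0 °C; cold aq. NaHCO3 wash; used at once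
Reagents that add atoms: phosphorus tribromide, BrP(Br)Br
Why: Bromination of a benzylic alcohol by PBr3 (displacement of the phosphite ester by bromide) is fast at 0 °C, and the bromide, activated by three ether oxygens, is carried forward without storage.

**Step 10**
Reactants: 14 5‑methylbenzene‑1,3‑diol (orcinol)
Product: 16 1‑(2,4‑dihydroxy‑6‑methylphenyl)ethan‑1‑one, via ketiminium chloride 15 (not isolated)
Conditions: MeCN, ZnCl2, HCl (g), Et2O, 0 °C; then H2O, 100 °C
Reagents that add atoms: acetonitrile, CC#N; water, O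
Why: Houben–Hoesch acylation, in which the nitrilium electrophile attacks orcinol para to one hydroxyl and ortho to the other, and hydrolysis of the ketiminium salt gives the ketone.

**Step 11**
Reactants: 16 1‑(2,4‑dihydroxy‑6‑methylphenyl)ethan‑1‑one
Product: 17 1‑[2,4‑bis(benzyloxy)‑6‑methylphenyl]ethan‑1‑one
Conditions: BnBr (2.5 equiv), K2CO3, DMF, 70 °C
Reagents that add atoms: benzyl bromide, BrCc1ccccc1
Why: Williamson ether synthesis, heated in DMF so that the hydroxyl hydrogen‑bonded to the ketone is alkylated as well.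

**Step 12**
Reactants: 17 1‑[2,4‑bis(benzyloxy)‑6‑methylphenyl]ethan‑1‑one
Product: 18 1‑[2,4‑bis(benzyloxy)‑6‑methylphenyl]butane‑1,3‑dione
Conditions: NaH (2.5 equiv), EtOAc, THF, 65 °C; then aq. HCl
Reagents that add atoms: ethyl acetate, CCOC(C)=O
Why: Crossed Claisen condensation of the methyl ketone enolate with ethyl acetate, driven by formation of the stabilised sodium β‑diketonate and occurring at the methyl carbon away from the hindered aryl group.

**Step 13**
Reactants: 18 1‑[2,4‑bis(benzyloxy)‑6‑methylphenyl]butane‑1,3‑dione; 13 [2,6‑bis(benzyloxy)‑3‑(bromomethyl)‑4‑methoxyphenyl][4‑(benzyloxy)‑2‑methoxy‑6‑methylphenyl]methanone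
Product: 20 1‑[2,4‑bis(benzyloxy)‑6‑methylphenyl]‑5‑{2,4‑bis(benzyloxy)‑3‑[4‑(benzyloxy)‑2‑methoxy‑6‑methylbenzoyl]‑6‑methoxyphenyl}pentane‑1,3‑dione, via dilithium dianion 19 (not isolated)
Conditions: LiN(i‑Pr)2 (2.2 equiv per 18), THF, 0 °C; then 13 (0.7 equiv), −78 → 0 °C; aq. NH4Cl
Reagents that add atoms: none
Why: Alkylation of a β‑diketone dianion takes place at the terminal, less stabilised carbanion and not at the central carbon, so the benzylic bromide is attached at C4 of the future pentanedione, and the excess dianion should consume the labile bromide at low temperature.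

**Step 14**
Reactants: 20 1‑[2,4‑bis(benzyloxy)‑6‑methylphenyl]‑5‑{2,4‑bis(benzyloxy)‑3‑[4‑(benzyloxy)‑2‑methoxy‑6‑methylbenzoyl]‑6‑methoxyphenyl}pentane‑1,3‑dione
Product: 21 1‑[2,4‑bis(benzyloxy)‑6‑methylphenyl]‑5‑{2,4‑bis(benzyloxy)‑3‑[4‑(benzyloxy)‑2‑methoxy‑6‑methylbenzoyl]‑6‑methoxyphenyl}‑1,3‑bis(trimethylsilyloxy)penta‑1,3‑diene
Conditions: Me3SiOTf (2.4 equiv), Et3N (3 equiv), Et2O, 0 → 20 °C; ammonium salt separated, solvent removed, no aqueous work‑up
Reagents that add atoms: trimethylsilyl trifluoromethanesulfonate, C[Si](C)(C)OS(=O)(=O)C(F)(F)F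
Why: Silyl enol ether formation by soft enolisation silylates the chelated enol and then removes a γ‑hydrogen, available only on the CH2 next to the aliphatic‑side carbonyl, to give the 1,3‑bis(silyloxy)‑1,3‑diene, while the diaryl ketone has no α‑hydrogen.

**Step 15**
Reactants: 21 1‑[2,4‑bis(benzyloxy)‑6‑methylphenyl]‑5‑{2,4‑bis(benzyloxy)‑3‑[4‑(benzyloxy)‑2‑methoxy‑6‑methylbenzoyl]‑6‑methoxyphenyl}‑1,3‑bis(trimethylsilyloxy)penta‑1,3‑diene; 22 malonyl dichloride
Product: 24 [2,4‑bis(benzyloxy)‑6‑methylphenyl](3‑{[2,4‑bis(benzyloxy)‑3‑[4‑(benzyloxy)‑2‑methoxy‑6‑methylbenzoyl]‑6‑methoxyphenyl]methyl}‑2,4,6‑trihydroxyphenyl)methanone, via acid chloride 23 (not isolated)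
Conditions: 22 (1.1 equiv, slow addition), Me3SiOTf (0.2 equiv), CH2Cl2 (0.01 M), −78 → 20 °C; then 1 M HCl/THF work‑up
Reagents that add atoms: none
Why: Proposed new method: the terminal diene carbon of 21 (C4 of the pentanedione) should attack one acyl chloride of 22 in a Mukaiyama‑type C‑acylation with loss of Me3SiCl to give acid chloride 23, whose remaining silyl enol ether carbon (C2, between the two carbonyls) then attacks the second acyl chloride, again losing Me3SiCl, and the resulting 2‑aroylcyclohexane‑1,3,5‑trione tautomerises to the aromatic triol. The closest known reactions are the formal [3+3] cyclisations of 1,3‑bis(silyl enol ethers) with 1,3‑dielectrophiles, their acylation by acid chlorides at the terminal carbon, and the formation of 4‑hydroxy‑2‑pyranones from malonyl dichloride and ketones or 1,3‑diketones. Ring A closes in a 6‑(enolexo)‑exo‑trig mode, the attacking enol double bond lying outside the new ring, and no stereocentre is created. The regiochemistry cannot go astray because C2 and C4 are the only nucleophilic carbons and either order of the two acylations leads to the same ring. The step needs C‑ over O‑acylation in the closure (O‑closure would give a 4‑hydroxy‑2‑pyranone), which the soft silyl enol ether carbon, the base‑free Me3SiOTf‑activated conditions and the gain of aromaticity should favour, while slow addition at high dilution suppresses oligomers. The ethers and the hindered diaryl ketone are inert to the acid chloride at low temperature, and the silyl dienol ether is far more nucleophilic than the single free CH of ring C.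

**Step 16**
Reactants: 24 [2,4‑bis(benzyloxy)‑6‑methylphenyl](3‑{[2,4‑bis(benzyloxy)‑3‑[4‑(benzyloxy)‑2‑methoxy‑6‑methylbenzoyl]‑6‑methoxyphenyl]methyl}‑2,4,6‑trihydroxyphenyl)methanone
Product: 25 [2,4‑bis(benzyloxy)‑6‑methylphenyl](3‑{[2,4‑bis(benzyloxy)‑3‑[4‑(benzyloxy)‑2‑methoxy‑6‑methylbenzoyl]‑6‑methoxyphenyl]methyl}‑2,6‑dihydroxy‑4‑methoxyphenyl)methanone
Conditions: Me2SO4 (1.05 equiv), K2CO3 (1.1 equiv), acetone, 0 → 20 °C
Reagents that add atoms: dimethyl sulfate, COS(=O)(=O)OC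
Why: Williamson methylation with one equivalent should take the hydroxyl para to the ketone, the most acidic one and the only one never held in the hydrogen bond to the carbonyl, as in the para‑selective O‑methylation of 2,4,6‑trihydroxyaryl ketones.

**Step 17**
Reactants: 25 [2,4‑bis(benzyloxy)‑6‑methylphenyl](3‑{[2,4‑bis(benzyloxy)‑3‑[4‑(benzyloxy)‑2‑methoxy‑6‑methylbenzoyl]‑6‑methoxyphenyl]methyl}‑2,6‑dihydroxy‑4‑methoxyphenyl)methanone
Product: 26 (2,4‑dihydroxy‑6‑methylphenyl)[2,6‑dihydroxy‑3‑{[2,4‑dihydroxy‑3‑(4‑hydroxy‑2‑methoxy‑6‑methylbenzoyl)‑6‑methoxyphenyl]methyl}‑4‑methoxyphenyl]methanone (CNP0596095.0)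
Conditions: H2 (1 atm), 10% Pd/C, EtOAc/MeOH, 20 °C
Reagents that add atoms: none
Why: Catalytic hydrogenolysis cleaves the five benzyl aryl ethers, while the two hindered diaryl ketones and the diarylmethane bridge should survive if the reaction is stopped once debenzylation is complete.

**Compound list**

1 | 5‑methoxybenzene‑1,3‑diol | COc1cc(O)cc(O)c1 | starting material
2 | 2‑iodo‑5‑methoxybenzene‑1,3‑diol | COc1cc(O)c(I)c(O)c1 | intermediate
3 | 1,3‑bis(benzyloxy)‑2‑iodo‑5‑methoxybenzene | COc1cc(OCc2ccccc2)c(I)c(OCc2ccccc2)c1 | intermediate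
4 | 2,4‑dihydroxy‑6‑methylbenzaldehyde | Cc1cc(O)cc(O)c1C=O | starting material
5 | 4‑(benzyloxy)‑2‑hydroxy‑6‑methylbenzaldehyde | Cc1cc(OCc2ccccc2)cc(O)c1C=O | intermediate
6 | 4‑(benzyloxy)‑2‑methoxy‑6‑methylbenzaldehyde | COc1cc(OCc2ccccc2)cc(C)c1C=O | intermediate
7 | [2,6‑bis(benzyloxy)‑4‑methoxyphenyl]lithium (not isolated) | [Li]c1c(OCc2ccccc2)cc(OC)cc1OCc1ccccc1 | intermediate
8 | (±)‑[2,6‑bis(benzyloxy)‑4‑methoxyphenyl][4‑(benzyloxy)‑2‑methoxy‑6‑methylphenyl]methanol (racemic) | COc1cc(OCc2ccccc2)c(C(O)c2c(C)cc(OCc3ccccc3)cc2OC)c(OCc2ccccc2)c1 | intermediate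
9 | [2,6‑bis(benzyloxy)‑4‑methoxyphenyl][4‑(benzyloxy)‑2‑methoxy‑6‑methylphenyl]methanone | COc1cc(OCc2ccccc2)c(C(=O)c2c(C)cc(OCc3ccccc3)cc2OC)c(OCc2ccccc2)c1 | intermediate
10 | N‑({2,4‑bis(benzyloxy)‑3‑[4‑(benzyloxy)‑2‑methoxy‑6‑methylbenzoyl]‑6‑methoxyphenyl}methylidene)‑N‑methylmethanaminium chloride (not isolated) | COc1cc(OCc2ccccc2)c(C(=O)c2c(C)cc(OCc3ccccc3)cc2OC)c(OCc2ccccc2)c1C=[N+](C)C.[Cl-] | intermediate
11 | 2,4‑bis(benzyloxy)‑3‑[4‑(benzyloxy)‑2‑methoxy‑6‑methylbenzoyl]‑6‑methoxybenzaldehyde | COc1cc(OCc2ccccc2)c(C(=O)c2c(C)cc(OCc3ccccc3)cc2OC)c(OCc2ccccc2)c1C=O | intermediate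
12 | [2,6‑bis(benzyloxy)‑3‑(hydroxymethyl)‑4‑methoxyphenyl][4‑(benzyloxy)‑2‑methoxy‑6‑methylphenyl]methanone | COc1cc(OCc2ccccc2)c(C(=O)c2c(C)cc(OCc3ccccc3)cc2OC)c(OCc2ccccc2)c1CO | intermediate
13 | [2,6‑bis(benzyloxy)‑3‑(bromomethyl)‑4‑methoxyphenyl][4‑(benzyloxy)‑2‑methoxy‑6‑methylphenyl]methanone | COc1cc(OCc2ccccc2)c(C(=O)c2c(C)cc(OCc3ccccc3)cc2OC)c(OCc2ccccc2)c1CBr | intermediate
14 | 5‑methylbenzene‑1,3‑diol (orcinol) | Cc1cc(O)cc(O)c1 | starting material
15 | 1‑(2,4‑dihydroxy‑6‑methylphenyl)ethan‑1‑iminium chloride (not isolated) | CC(=[NH2+])c1c(C)cc(O)cc1O.[Cl-] | intermediate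
16 | 1‑(2,4‑dihydroxy‑6‑methylphenyl)ethan‑1‑one | CC(=O)c1c(C)cc(O)cc1O | intermediate
17 | 1‑[2,4‑bis(benzyloxy)‑6‑methylphenyl]ethan‑1‑one | CC(=O)c1c(C)cc(OCc2ccccc2)cc1OCc1ccccc1 | intermediate
18 | 1‑[2,4‑bis(benzyloxy)‑6‑methylphenyl]butane‑1,3‑dione | CC(=O)CC(=O)c1c(C)cc(OCc2ccccc2)cc1OCc1ccccc1 | intermediate
19 | dilithium 1‑[2,4‑bis(benzyloxy)‑6‑methylphenyl]buta‑1,3‑diene‑1,3‑diolate (dianion of 18, not isolated) | [Li+].[Li+].C=C([O-])C=C([O-])c1c(C)cc(OCc2ccccc2)cc1OCc1ccccc1 | intermediate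
20 | 1‑[2,4‑bis(benzyloxy)‑6‑methylphenyl]‑5‑{2,4‑bis(benzyloxy)‑3‑[4‑(benzyloxy)‑2‑methoxy‑6‑methylbenzoyl]‑6‑methoxyphenyl}pentane‑1,3‑dione | Cc1cc(OCc2ccccc2)cc(OCc2ccccc2)c1C(=O)CC(=O)CCc1c(OC)cc(OCc2ccccc2)c(C(=O)c2c(C)cc(OCc3ccccc3)cc2OC)c1OCc1ccccc1 | intermediate
21 | 1‑[2,4‑bis(benzyloxy)‑6‑methylphenyl]‑5‑{2,4‑bis(benzyloxy)‑3‑[4‑(benzyloxy)‑2‑methoxy‑6‑methylbenzoyl]‑6‑methoxyphenyl}‑1,3‑bis(trimethylsilyloxy)penta‑1,3‑diene (enol ether geometry not defined) | Cc1cc(OCc2ccccc2)cc(OCc2ccccc2)c1C(O[Si](C)(C)C)=CC(O[Si](C)(C)C)=CCc1c(OC)cc(OCc2ccccc2)c(C(=O)c2c(C)cc(OCc3ccccc3)cc2OC)c1OCc1ccccc1 | intermediate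
22 | malonyl dichloride (propanedioyl dichloride) | O=C(Cl)CC(=O)Cl | starting material
23 | 7‑[2,4‑bis(benzyloxy)‑6‑methylphenyl]‑4‑({2,4‑bis(benzyloxy)‑3‑[4‑(benzyloxy)‑2‑methoxy‑6‑methylbenzoyl]‑6‑methoxyphenyl}methyl)‑3,5‑dioxo‑7‑(trimethylsilyloxy)hept‑6‑enoyl chloride (racemic, not isolated) | Cc1cc(OCc2ccccc2)cc(OCc2ccccc2)c1C(O[Si](C)(C)C)=CC(=O)C(Cc1c(OC)cc(OCc2ccccc2)c(C(=O)c2c(C)cc(OCc3ccccc3)cc2OC)c1OCc1ccccc1)C(=O)CC(=O)Cl | intermediate
24 | [2,4‑bis(benzyloxy)‑6‑methylphenyl](3‑{[2,4‑bis(benzyloxy)‑3‑[4‑(benzyloxy)‑2‑methoxy‑6‑methylbenzoyl]‑6‑methoxyphenyl]methyl}‑2,4,6‑trihydroxyphenyl)methanone | Oc1cc(O)c(C(=O)c2c(C)cc(OCc3ccccc3)cc2OCc2ccccc2)c(O)c1Cc1c(OC)cc(OCc2ccccc2)c(C(=O)c2c(C)cc(OCc3ccccc3)cc2OC)c1OCc1ccccc1 | intermediate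
25 | [2,4‑bis(benzyloxy)‑6‑methylphenyl](3‑{[2,4‑bis(benzyloxy)‑3‑[4‑(benzyloxy)‑2‑methoxy‑6‑methylbenzoyl]‑6‑methoxyphenyl]methyl}‑2,6‑dihydroxy‑4‑methoxyphenyl)methanone | COc1cc(O)c(C(=O)c2c(C)cc(OCc3ccccc3)cc2OCc2ccccc2)c(O)c1Cc1c(OC)cc(OCc2ccccc2)c(C(=O)c2c(C)cc(OCc3ccccc3)cc2OC)c1OCc1ccccc1 | intermediate
26 | (2,4‑dihydroxy‑6‑methylphenyl)[2,6‑dihydroxy‑3‑{[2,4‑dihydroxy‑3‑(4‑hydroxy‑2‑methoxy‑6‑methylbenzoyl)‑6‑methoxyphenyl]methyl}‑4‑methoxyphenyl]methanone | COc1cc(O)c(C(=O)c2c(C)cc(O)cc2O)c(O)c1Cc1c(OC)cc(O)c(C(=O)c2c(C)cc(O)cc2OC)c1O | target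

**Totals**

Total step count: 17.
Longest linear sequence: 12 steps (steps 1, 2, 5–9 and 13–17, from 1 to 26; the branch from 4 is equally long).

**Steps most likely to fail**

1. Step 15 (key step). The ring closure may go through an enol oxygen instead of carbon, intermolecular acylation may give oligomers, or 21 may lose its silyl groups to adventitious HCl before the first C–C bond forms. The fallback uses known reaction types only, sets out from 21 and forms the two ring bonds in separate operations. Acylation of 21 at its terminal carbon with methyl 3‑chloro‑3‑oxopropanoate (CH2Cl2, −78 → 20 °C, aqueous work‑up), a mono‑acid chloride that cannot cyclise at this stage, should give methyl 7‑[2,4‑bis(benzyloxy)‑6‑methylphenyl]‑4‑({2,4‑bis(benzyloxy)‑3‑[4‑(benzyloxy)‑2‑methoxy‑6‑methylbenzoyl]‑6‑methoxyphenyl}methyl)‑3,5,7‑trioxoheptanoate F1. Mg(OMe)2 in MeOH at reflux should then bring about the Claisen cyclisation of the C6 carbanion onto the ester, the established conversion of 3,5,7‑triketo esters into acylphloroglucinols. This returns to the route at 24.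

2. Step 13 (with the bromide made in step 9). The benzylic bromide, activated by three ether oxygens, may ionise and self‑condense or hydrolyse before or during the alkylation, and proton transfer may compete with substitution. The fallback sets out from aldehyde 11 and diketone 18 and avoids any benzylic halide. A boron‑templated aldol condensation at the terminal methyl of 18 (B2O3, B(OBu)3, n‑BuNH2, EtOAc, 70 °C; then dilute HCl) should give (E)‑1‑[2,4‑bis(benzyloxy)‑6‑methylphenyl]‑5‑{2,4‑bis(benzyloxy)‑3‑[4‑(benzyloxy)‑2‑methoxy‑6‑methylbenzoyl]‑6‑methoxyphenyl}pent‑4‑ene‑1,3‑dione F2. Hydrogenation of its C=C over Pd/C poisoned by Ph2S (H2 1 atm, EtOAc), a catalyst that leaves benzyl ethers and aryl ketones untouched, returns to the route at 20.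

3. Step 1. Iodination may go to the carbon between hydroxyl and methoxyl, or run on to di‑iodination, which would place the later ketone on the wrong ring C carbon. The fallback sets out from 1 and fixes the site by directed ortho‑metalation. MeOCH2Cl with i‑Pr2NEt in CH2Cl2 gives 1‑methoxy‑3,5‑bis(methoxymethoxy)benzene F3. n‑BuLi (THF, 0 °C) removes the proton between the two acetal groups to give [4‑methoxy‑2,6‑bis(methoxymethoxy)phenyl]lithium F4, which adds to aldehyde 6 to give (±)‑[4‑(benzyloxy)‑2‑methoxy‑6‑methylphenyl][4‑methoxy‑2,6‑bis(methoxymethoxy)phenyl]methanol F5. Dess–Martin oxidation gives [4‑(benzyloxy)‑2‑methoxy‑6‑methylphenyl][4‑methoxy‑2,6‑bis(methoxymethoxy)phenyl]methanone F6. HCl in MeOH removes both acetals to give [4‑(benzyloxy)‑2‑methoxy‑6‑methylphenyl](2,6‑dihydroxy‑4‑methoxyphenyl)methanone F7. Benzylation (BnBr, K2CO3, DMF, 70 °C) returns to the route at 9.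

**Further compounds**

F1 | step 15 | methyl 7‑[2,4‑bis(benzyloxy)‑6‑methylphenyl]‑4‑({2,4‑bis(benzyloxy)‑3‑[4‑(benzyloxy)‑2‑methoxy‑6‑methylbenzoyl]‑6‑methoxyphenyl}methyl)‑3,5,7‑trioxoheptanoate (racemic) | COC(=O)CC(=O)C(Cc1c(OC)cc(OCc2ccccc2)c(C(=O)c2c(C)cc(OCc3ccccc3)cc2OC)c1OCc1ccccc1)C(=O)CC(=O)c1c(C)cc(OCc2ccccc2)cc1OCc1ccccc1
F2 | step 13 | (E)‑1‑[2,4‑bis(benzyloxy)‑6‑methylphenyl]‑5‑{2,4‑bis(benzyloxy)‑3‑[4‑(benzyloxy)‑2‑methoxy‑6‑methylbenzoyl]‑6‑methoxyphenyl}pent‑4‑ene‑1,3‑dione | Cc1cc(OCc2ccccc2)cc(OCc2ccccc2)c1C(=O)CC(=O)/C=C/c1c(OC)cc(OCc2ccccc2)c(C(=O)c2c(C)cc(OCc3ccccc3)cc2OC)c1OCc1ccccc1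
F3 | step 1 | 1‑methoxy‑3,5‑bis(methoxymethoxy)benzene | COCOc1cc(OC)cc(OCOC)c1
F4 | step 1 | [4‑methoxy‑2,6‑bis(methoxymethoxy)phenyl]lithium | [Li]c1c(OCOC)cc(OC)cc1OCOC
F5 | step 1 | (±)‑[4‑(benzyloxy)‑2‑methoxy‑6‑methylphenyl][4‑methoxy‑2,6‑bis(methoxymethoxy)phenyl]methanol (racemic) | COCOc1cc(OC)cc(OCOC)c1C(O)c1c(C)cc(OCc2ccccc2)cc1OC
F6 | step 1 | [4‑(benzyloxy)‑2‑methoxy‑6‑methylphenyl][4‑methoxy‑2,6‑bis(methoxymethoxy)phenyl]methanone | COCOc1cc(OC)cc(OCOC)c1C(=O)c1c(C)cc(OCc2ccccc2)cc1OC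
F7 | step 1 | [4‑(benzyloxy)‑2‑methoxy‑6‑methylphenyl](2,6‑dihydroxy‑4‑methoxyphenyl)methanone | COc1cc(O)c(C(=O)c2c(C)cc(OCc3ccccc3)cc2OC)c(O)c1
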